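| flask | starting material | partner | remark | time |
|---|---|---|---|---|
| blue | 0.25 M | 1.8 equiv | run made earlier |  |
| teal | 0.12 M | 1.8 equiv | run made earlier |  |
| red | 0.19 M | 1.8 equiv | run made earlier |  |
| cedar | 0.25 M (fed, over 25 h) | 1.80 equiv | all else is in the flask from the start; the feed brings no volume worth counting | 40 h |
| oak | 0.25 M | 1.80 equiv (fed, over 25 h) | all else is in the flask from the start; the feed brings no volume worth counting | 40 h |
| birch | 0.25 M | 1.80 equiv | everything together at the start | 40 h |

| blue: time / h | blue: mono adduct / % | teal: time / h | teal: mono adduct / % | red: time / h | red: mono adduct / % |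
|---|---|---|---|---|---|
| 2.00 | 20 | 2.00 | 10 | 1.33 | 10 |
| 3.00 | 27 | 3.00 | 16 | 4.00 | 30 |
| 4.00 | 34 | 4.00 | 16 | 6.00 | 35 |
| 6.00 | 41 | 6.00 | 24 | 10.0 | 48 |
| 10.0 | 51 | 10.0 | 33 | 15.0 | 59 |
| 15.0 | 65 | 15.0 | 45 | 20.0 | 66 |
| 25.0 | 76 | 25.0 | 61 | 25.0 | 71 |

(readings scatter by 1.5 percentage points)
- the analysis behind the earlier runs scatters by 1.5 percentage points, standard deviation
- a reading or a percentage of mono adduct counts all its forms, free or not
- the flask that comes out highest in amount of mono adduct, in percent of the starting material charged, or "all alike" when all lie within 1.5 percentage points (cedar / oak / birch / all alike)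
- mono adduct at the end, in percent of the starting material charged, cedar
- mono adduct at the end, in percent of the starting material charged, oak
- mono adduct at the end, in percent of the starting material charged, birch

- A ratio of 1.80 equiv of partner to starting material, the limiting reagent, is charged to cedar, oak and birch alike, and blue has birch's concentration, so I take the blue curve as the zero of my scale and ask how old the fed reagent is at the end.
- In one extreme I hold the fed charge back and pour it in at 25 h; 15.0 h remain, and blue reads 65% at that age.
- In the other extreme the charge goes in at the start, which is birch itself, with the whole 40 h.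
- A steady feed is symmetric about its midpoint, so I place the fed flasks between these extremes by the mean age of the fed charge, the time minus half the feed time, 27.5 h.
- Carrying blue's last slope past its last reading to that age gives 78.8% for cedar and oak, and I expect this to err high, since blue's last slope is less than the one before it; birch is older on a rising curve, so I put it first.
- The forecast names birch, with 76% for cedar, 77% for oak and 85% for birch, reckoned on a fitted rate law that reads the bending of the curves as “product inhibition rather than catalyst aging” and stepped through the feeds by hand, and it sets the fed flasks apart and below my figure.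
- The flasks give 72.7% for cedar, 77.1% for oak and 81.3% for birch, so birch stands highest. Double product ends at 8.02% in cedar and 5.02% in oak. Read at the mean age of 27.5 h, my figure stands 1.7 percentage points above oak and 6 points above cedar.

    starting material + partner → mono adduct + released group (k = 7.24 × 10⁻⁵ /M/s)
    partner + other mono adduct → double product + released group (k = 4.97 × 10⁻⁶ /M/s)
    starting material + partner → other mono adduct + released group (k = 5.17 × 10⁻⁶ /M/s)
    partner + mono adduct → double product + released group (k = 1.15 × 10⁻⁴ /M/s)
    starting material → decomposition product (k = 1.49 × 10⁻⁸ /s)
    crystals ⇌ mono adduct, rate k6*(cs6 - [mono adduct]) while solid is left; crystals form when [mono adduct] > cs6 (solubility = 2.80 mM, k = 0.00157 /s)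

- For a neighbour of cedar at 0.15 M, the same reading at 27.5 h gives 65.0% on teal and 74.0% on red, hence 68.9% between them and 62.9% after cedar's gap; the computed flask gives 62.5%.

(The readings are simulated with made-up constants; the scatter is artificial.)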